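**Strategy.** The pyran ring is made last, from the five-membered O-ring of a dispiro dihydrobenzofuran. In this precursor the ring oxygen O1 sits on the spiro carbon C3, anti to a hydroxyl on C2 of the adjoining cyclopentane. Ionisation at C2 lets O1 bridge to C2 (aryloxiranium ion); AlMe3 then methylates C3 with inversion. One operation moves O1 from C3 to C2, expands the ring O1–C3–C4–C4a–C8a to the pyran O1–C2–C3–C4–C4a–C8a, creates the quaternary C3–CH3 centre and fixes the cis ring fusion. It exploits the anti relationship of O1 (on C2) and CH3 (on C3) in the target. The precursor is assembled from a dihydrobenzofuran ester, a two-carbon linker and (+)-menthone.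

Key step: step 9

Remark: locants follow the chroman core of the target and are kept for the same atoms in every intermediate: O1, C2 (O–CH), C3 (C–CH3), C4 (CH–isobutyl), C4a, C5–C8, C8a; C3' and C4' are the cyclopentane CH2 groups, C5' the spiro carbon, C6'=C7' the ring alkene (isopropyl on C7'), C8', C9' and C10' (CH–CH3) the rest of the six-membered carbocycle. (+)-Menthone and 2-bromoethyl triflate are taken as purchasable.

Step 1
Reactants: 1 2-hydroxy-4,6-dimethoxybenzaldehyde; 2 isobutylmagnesium bromide
Product: 3 2-(1-hydroxy-3-methylbutyl)-3,5-dimethoxyphenol (racemic)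
Conditions: iBuMgBr (2.2 equiv), THF, 0 °C → rt; H2O
Reagents that add atoms: isobutylmagnesium bromide, CC(C)C[Mg]Br
Why: Grignard addition to the aldehyde (after deprotonation of the phenol) should give the benzylic alcohol; the new centre is racemic and is erased when the o-quinone methide is formed in step 3.

Step 2
Reactants: 3 2-(1-hydroxy-3-methylbutyl)-3,5-dimethoxyphenol; 4 sodium 4-methylbenzenesulfinate
Product: 5 3,5-dimethoxy-2-[3-methyl-1-(4-methylbenzenesulfonyl)butyl]phenol (racemic)
Conditions: HCO2H–H2O, rt
Reagents that add atoms: sodium 4-methylbenzenesulfinate, Cc1ccc(cc1)S(=O)[O-].[Na+]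
Why: Acid-promoted SN1 substitution of the electron-rich benzylic alcohol by sulfinate sulfur should give the sulfone, a base-triggered o-quinone methide precursor.

Step 3
Reactants: 5 the sulfone; 6 ethyl (dimethylsulfuranylidene)acetate
Product: 8 ethyl (2S,3S)-4,6-dimethoxy-3-(2-methylpropyl)-2,3-dihydro-1-benzofuran-2-carboxylate, via o-quinone methide 7 (not isolated)
Conditions: Cs2CO3, chiral bis-urea hydrogen-bond catalyst from trans-cyclohexane-1,2-diamine (10 mol %), CH2Cl2, 0 °C
Reagents that add atoms: ethyl (dimethylsulfuranylidene)acetate, CCOC(=O)C=S(C)C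
Why: 1,4-Elimination of sulfinate gives 7, the ylide adds in Michael fashion and the phenoxide displaces Me2S (5-exo-tet), a [4+1] annulation that should give the trans ester, the catalyst bound to the carbonyl of 7 selecting the face of the methide carbon and so setting C4 (the catalyst antipode is taken if the sense proves opposite; any minor enantiomer becomes a separable diastereomer in step 5).

Step 4
Reactants: 8 the trans ester; 9 2-bromoethyl trifluoromethanesulfonate
Product: 11 ethyl (2R,3S)-2-(2-bromoethyl)-4,6-dimethoxy-3-(2-methylpropyl)-2,3-dihydro-1-benzofuran-2-carboxylate, via lithium enolate 10 (not isolated)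
Conditions: LiN(iPr)2, THF, −78 °C; then 9, −78 → −20 °C
Reagents that add atoms: 2-bromoethyl trifluoromethanesulfonate, BrCCOS(=O)(=O)C(F)(F)F
Why: Ester enolate alkylation (SN2 at the triflate carbon, far faster than at C–Br) should occur anti to the neighbouring isobutyl group, so at the now quaternary C3 the new chain (C3'–C4') is trans and the ester carbon (C2) cis to isobutyl.

Step 5
Reactants: 12 (+)-menthone; 11 the bromo ester
Product: 14 ethyl (2R,3S)-4,6-dimethoxy-2-{2-[(1R,3R,6S)-6-methyl-2-oxo-3-(propan-2-yl)cyclohexyl]ethyl}-3-(2-methylpropyl)-2,3-dihydro-1-benzofuran-2-carboxylate, via lithium enolate 13 (not isolated)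
Conditions: LiN(iPr)2, THF, −78 °C (on 12); then 11, HMPA, −78 → 0 °C
Reagents that add atoms: none
Why: The kinetic enolate at the CH2 of menthone (C5') should be alkylated by the primary bromide (SN2), mainly trans to the C10' methyl; the configurations at C5' and C7' do not matter because both carbons are re-enolised in steps 6 and 7.

Step 6
Reactants: 14 the keto ester
Product: 16 dispiro diketone, via lithium enolate 15 (not isolated)
Conditions: LiN(SiMe3)2, THF, −78 → 0 °C; AcOH
Reagents that add atoms: none
Why: Intramolecular Claisen (Dieckmann-type) acylation, 5-(enol-exo)-exo-trig, of the C5' enolate (the C7' enolate equilibrates and cannot close a five-membered ring) should form the cyclopentanone, the enolate being attacked opposite the pseudo-axial C10' methyl so that the new C5'–C2 bond is trans and C4' cis to that methyl.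

Step 7
Reactants: 16 the dispiro diketone; 17 N-phenylbis(trifluoromethanesulfonimide)
Product: 19 C6'=C7' enol triflate of 16, via potassium enolate 18 (not isolated)
Conditions: KN(SiMe3)2, THF, −78 °C; then 17, −78 → 0 °C
Reagents that add atoms: N-phenylbis(trifluoromethanesulfonimide), O=S(=O)(N(c1ccccc1)S(=O)(=O)C(F)(F)F)C(F)(F)F
Why: C7'–H is the only enolisable position (the C2 ketone lies between two quaternary carbons), so enolate O-triflation should be regiospecific; the enol triflate masks the ketone, is the precursor of the ring alkene and is too electron-poor to act as a neighbouring π-donor in step 9.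

Step 8
Reactants: 19 the enol triflate ketone
Product: 20 C2 alcohol (hydroxyl trans to O1)
Conditions: iBu2AlH, CH2Cl2, −78 °C
Reagents that add atoms: none
Why: Hydride reduction under steric approach control should deliver hydrogen on the ketone face that carries the small ring oxygen O1, because the other face is covered by the C4 branch whose isobutyl group lies cis to C2, giving the C2 carbinol trans to O1 and cis to C4.

Step 9
Reactants: 20 the trans alcohol; 21 trimethylaluminium
Product: 24 ring-expanded cis-fused chroman enol triflate, via alkyl triflate 22 (not isolated), via aryloxiranium triflate 23 (not isolated)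
Conditions: Tf2O, 2,6-di-tert-butyl-4-methylpyridine, CH2Cl2, −78 °C; then AlMe3 (hexane), −78 → 0 °C
Reagents that add atoms: trimethylaluminium, C[Al](C)C
Why: Proposed new method: the C2 triflate 22, which cannot eliminate because both neighbours are quaternary, should ionise with backside participation of the anti-periplanar ring oxygen O1 (3-exo-tet) to the bridged aryloxiranium ion 23, and the aluminate [Me3Al–OTf]− then transfers CH3 to the tertiary carbon C3 with cleavage of O1–C3, so that O1 ends on C2 and the five-membered ring O1–C3–C4–C4a–C8a becomes the six-membered pyran O1–C2–C3–C4–C4a–C8a. The closest known reactions are the rearrangement–ring expansion of 2-(1-sulfonyloxyalkyl) cyclic ethers through oxiranium ions, the interconversion of 2-(halomethyl)dihydrobenzofurans and 3-halochromans, and the methylation of epoxides at the more substituted carbon and of tertiary cation precursors by AlMe3. The pyran is not closed by a new cyclisation but arises by migration of O1; only the transient three-membered ring is closed. C2 is inverted by O1 and C3 is inverted by CH3, so O1 and CH3 end anti and H-2 and CH3 cis (cis ring fusion) by mechanism and not by reagent approach. The step needs O1, and not C4 or a C5' substituent, to participate, and CH3 to enter at C3 and not at C2: only O1 is anti to the leaving group on the C3 side (C4 is syn), the enol triflate is a deactivated π-system, and C3 is the tertiary, more cation-stabilising terminus whereas C2 is a doubly neopentyl carbon.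

Step 10
Reactants: 24 the chroman enol triflate
Product: 25 5,7-dimethoxy chroman with the C6'=C7' alkene
Conditions: Pd(OAc)2, PPh3, Bu3N, HCO2H, DMF, 60 °C
Reagents that add atoms: none
Why: Palladium-catalysed formate reduction of the enol triflate (oxidative addition to zerovalent palladium, formate-to-hydride exchange with loss of CO2, reductive elimination) should leave the C6'=C7' double bond in place and touch nothing else.

Step 11
Reactants: 25 the dimethoxy chroman; 26 N,N-dimethylformamide
Product: 28 6,8-diformyl-5,7-dimethoxy chroman, via lithium aminoalkoxide 27 (not isolated)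
Conditions: n-BuLi, TMEDA, THF, 0 °C; DMF, −78 °C; then s-BuLi, −78 → −40 °C; DMF; aq. HCl
Reagents that add atoms: N,N-dimethylformamide, CN(C)C=O
Why: Directed ortho-lithiation at C6 and then C8 (each flanked by two ether oxygens) with DMF formylation should give the dialdehyde in one pot, the first adduct surviving as its lithium aminoalkoxide, under basic conditions that spare the trisubstituted alkene.

Step 12
Reactants: 28 the dialdehyde bis(methyl ether)
Product: 29 target CNP0121396.2
Conditions: BCl3, CH2Cl2, −78 → 0 °C; H2O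
Reagents that add atoms: none
Why: Chelation-assisted cleavage of the two aryl methyl ethers ortho to formyl groups (chloride attacks the methyl carbon, SN2) should free both phenols, while the ring ether survives because C2 is a doubly neopentyl secondary carbon that neither ionises nor accepts chloride.

**Compound list**

1 | 2-hydroxy-4,6-dimethoxybenzaldehyde | O=Cc1c(O)cc(OC)cc1OC | starting material
2 | isobutylmagnesium bromide | CC(C)C[Mg]Br | starting material
3 | (±)-2-(1-hydroxy-3-methylbutyl)-3,5-dimethoxyphenol | CC(C)CC(O)c1c(O)cc(OC)cc1OC | intermediate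
4 | sodium 4-methylbenzenesulfinate | Cc1ccc(cc1)S(=O)[O-].[Na+] | starting material
5 | (±)-3,5-dimethoxy-2-[3-methyl-1-(4-methylbenzenesulfonyl)butyl]phenol | CC(C)CC(c1c(O)cc(OC)cc1OC)S(=O)(=O)c1ccc(C)cc1 | intermediate
6 | ethyl (dimethylsulfuranylidene)acetate | CCOC(=O)C=S(C)C | starting material
7 | o-quinone methide, 3,5-dimethoxy-6-(3-methylbutylidene)cyclohexa-2,4-dien-1-one (not isolated) | CC(C)CC=C1C(=O)C=C(OC)C=C1OC | intermediate
8 | ethyl (2S,3S)-4,6-dimethoxy-3-(2-methylpropyl)-2,3-dihydro-1-benzofuran-2-carboxylate (trans) | CC(C)C[C@H]1c2c(OC)cc(OC)cc2O[C@@H]1C(=O)OCC | intermediate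
9 | 2-bromoethyl trifluoromethanesulfonate | BrCCOS(=O)(=O)C(F)(F)F | starting material
10 | lithium enolate of 8 (not isolated) | CC(C)C[C@H]1c2c(OC)cc(OC)cc2OC1=C([O-])OCC.[Li+] | intermediate
11 | ethyl (2R,3S)-2-(2-bromoethyl)-4,6-dimethoxy-3-(2-methylpropyl)-2,3-dihydro-1-benzofuran-2-carboxylate (bromoethyl trans to isobutyl) | CC(C)C[C@H]1c2c(OC)cc(OC)cc2O[C@]1(C(=O)OCC)CCBr | intermediate
12 | (+)-menthone, (2R,5S)-5-methyl-2-(propan-2-yl)cyclohexan-1-one | C[C@H]1CC[C@H](C(C)C)C(=O)C1 | starting material
13 | kinetic lithium enolate of 12 at the CH2 (not isolated) | C[C@H]1CC[C@H](C(C)C)C([O-])=C1.[Li+] | intermediate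
14 | ethyl (2R,3S)-4,6-dimethoxy-2-{2-[(1R,3R,6S)-6-methyl-2-oxo-3-(propan-2-yl)cyclohexyl]ethyl}-3-(2-methylpropyl)-2,3-dihydro-1-benzofuran-2-carboxylate (epimers at C5' and C7' converge later) | CC(C)C[C@H]1c2c(OC)cc(OC)cc2O[C@]1(C(=O)OCC)CC[C@H]1C(=O)[C@@H](C(C)C)CC[C@@H]1C | intermediate
15 | lithium enolate of 14 at C5' (not isolated) | CC(C)C[C@H]1c2c(OC)cc(OC)cc2O[C@]1(C(=O)OCC)CCC1=C([O-])[C@@H](C(C)C)CC[C@@H]1C.[Li+] | intermediate
16 | dispiro diketone, 4,6-dimethoxy-6''-methyl-3-(2-methylpropyl)-3''-(propan-2-yl)-3H-dispiro[1-benzofuran-2,1'-cyclopentane-3',1''-cyclohexane]-2',2''-dione; O1 and C6' on the same face of the cyclopentanone, C2 trans to the C10' methyl, isobutyl cis to C2 | CC(C)C[C@H]1c2c(OC)cc(OC)cc2O[C@]12CC[C@@]3(C(=O)[C@@H](C(C)C)CC[C@@H]3C)C2=O | intermediate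
17 | N-phenylbis(trifluoromethanesulfonimide) | O=S(=O)(N(c1ccccc1)S(=O)(=O)C(F)(F)F)C(F)(F)F | starting material
18 | potassium enolate of 16 at C6'/C7' (not isolated) | CC(C)C[C@H]1c2c(OC)cc(OC)cc2O[C@]12CC[C@@]3(C([O-])=C(C(C)C)CC[C@@H]3C)C2=O.[K+] | intermediate
19 | C6'=C7' enol triflate of 16 (C2 ketone retained) | CC(C)C[C@H]1c2c(OC)cc(OC)cc2O[C@]12CC[C@@]3(C(OS(=O)(=O)C(F)(F)F)=C(C(C)C)CC[C@@H]3C)C2=O | intermediate
20 | C2 alcohol of 19; hydroxyl trans to O1, cis to C4 and to C10' | CC(C)C[C@H]1c2c(OC)cc(OC)cc2O[C@]12CC[C@@]3(C(OS(=O)(=O)C(F)(F)F)=C(C(C)C)CC[C@@H]3C)[C@@H]2O | intermediate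
21 | trimethylaluminium | C[Al](C)C | starting material
22 | C2 trifluoromethanesulfonate of 20 (not isolated) | CC(C)C[C@H]1c2c(OC)cc(OC)cc2O[C@]12CC[C@@]3(C(OS(=O)(=O)C(F)(F)F)=C(C(C)C)CC[C@@H]3C)[C@@H]2OS(=O)(=O)C(F)(F)F | intermediate
23 | aryloxiranium trifluoromethanesulfonate, O1 bonded to C8a, C3 and C2 (not isolated) | CC(C)C[C@H]1c2c(OC)cc(OC)cc2[O+]2[C@]13CC[C@@]4(C(OS(=O)(=O)C(F)(F)F)=C(C(C)C)CC[C@@H]4C)[C@@H]23.[O-]S(=O)(=O)C(F)(F)F | intermediate
24 | ring-expanded cis-fused chroman, 5,7-dimethoxy, C3 methyl, C6'=C7' enol triflate; (2S,3R,4R,5'S,10'S) | CC(C)C[C@H]1c2c(OC)cc(OC)cc2O[C@H]2[C@]1(C)CC[C@@]21C(OS(=O)(=O)C(F)(F)F)=C(C(C)C)CC[C@@H]1C | intermediate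
25 | 5,7-di-O-methyl analogue of the target without the two formyl groups; (2S,3R,4R,5'R,10'S) | CC(C)C[C@H]1c2c(OC)cc(OC)cc2O[C@H]2[C@]1(C)CC[C@@]21C=C(C(C)C)CC[C@@H]1C | intermediate
26 | N,N-dimethylformamide | CN(C)C=O | starting material
27 | lithium (dimethylamino)alkoxide of the C6 mono-adduct of 25 (not isolated; the C8 regioisomer converges) | CC(C)C[C@H]1c2c(OC)c(C([O-])N(C)C)c(OC)cc2O[C@H]2[C@]1(C)CC[C@@]21C=C(C(C)C)CC[C@@H]1C.[Li+] | intermediate
28 | 6,8-diformyl-5,7-dimethoxy compound (target bis(methyl ether)) | CC(C)C[C@H]1c2c(OC)c(C=O)c(OC)c(C=O)c2O[C@H]2[C@]1(C)CC[C@@]21C=C(C(C)C)CC[C@@H]1C | intermediate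
29 | CNP0121396.2, 6,8-diformyl-5,7-dihydroxy chroman cis-fused at C2–C3 to the spiro cyclopentane; (2S,3R,4R,5'R,10'S) | CC(C)C[C@H]1c2c(O)c(C=O)c(O)c(C=O)c2O[C@H]2[C@]1(C)CC[C@@]21C=C(C(C)C)CC[C@@H]1C | target

**Count and risks**

Total steps: 12. Longest linear sequence: 12 steps (1 → 29); (+)-menthone 12 and the small reagents enter as purchased materials.

Steps most likely to fail:

1. Step 9 (Proposed new method). Neighbouring-group control may be lost: the triflate may ionise with migration of C4 or of a C5' substituent instead of O1, the developing C3 cation may take a hydride from C4 before methyl transfer, or methyl may be delivered to C2. Fallback with known chemistry, in stages: alcohol 20 is mesylated (MsCl, Et3N) to mesylate F1. Heating F1 with LiCl in DMF lets O1 displace the mesylate and chloride open the oxiranium ion at C3, giving the ring-expanded tertiary chloride F2 (the established rearrangement–ring expansion of ether sulfonates with a heteroatom nucleophile). AlMe3 in CH2Cl2 then exchanges the tertiary chloride for methyl with O1 assistance (known methylation of tertiary chlorides) and the route is rejoined at 24.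

2. Step 6. C-acylation at the congested ester may be slow, with proton transfer to the unproductive C7' enolate and retro-Claisen cleavage of the non-enolisable 1,3-diketone by ethoxide. Fallback: keto ester 14 is saponified (KOH, EtOH–H2O, heat) to carboxylic acid F3 and converted with (COCl)2 into acid chloride F4. Soft enolisation of the ketone (MgBr2·OEt2, iPr2NEt, CH2Cl2) then effects intramolecular C-acylation by the far more reactive acyl chloride, returning to diketone 16.

3. Step 8. Facial selectivity of hydride delivery may be poor, because attack anti to the C3–O1 bond (a stereoelectronic preference) competes with steric control. Fallback that sets the carbinol by C–C bond formation instead: keto ester 14 is reduced (LiAlH4) to diol F5 and oxidised (Swern) to keto aldehyde F6. TMSOTf and Et3N give silyl enol ether F7 (not isolated; only the C5' isomer can cyclise), which undergoes an intramolecular Mukaiyama aldol addition to the non-enolisable aldehyde through an open transition state with the C=O anti to the C3–O1 dipole, giving silyl ether F8 with C2–O trans to O1. Enol triflation (KN(SiMe3)2, PhNTf2) gives enol triflate F9, and K2CO3 in MeOH removes the silyl group to rejoin the route at 20.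

**Further compounds**

F1 | step 9 | C2 methanesulfonate of 20 | CC(C)C[C@H]1c2c(OC)cc(OC)cc2O[C@]12CC[C@@]3(C(OS(=O)(=O)C(F)(F)F)=C(C(C)C)CC[C@@H]3C)[C@@H]2OS(C)(=O)=O
F2 | step 9 | ring-expanded chroman with chlorine on C3 (anti to O1) and the C6'=C7' enol triflate | CC(C)C[C@H]1c2c(OC)cc(OC)cc2O[C@H]2[C@]1(Cl)CC[C@@]21C(OS(=O)(=O)C(F)(F)F)=C(C(C)C)CC[C@@H]1C
F3 | step 6 | carboxylic acid from 14 | CC(C)C[C@H]1c2c(OC)cc(OC)cc2O[C@]1(C(=O)O)CC[C@H]1C(=O)[C@@H](C(C)C)CC[C@@H]1C
F4 | step 6 | acid chloride of F3 | CC(C)C[C@H]1c2c(OC)cc(OC)cc2O[C@]1(C(=O)Cl)CC[C@H]1C(=O)[C@@H](C(C)C)CC[C@@H]1C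
F5 | step 8 | diol from 14 (primary alcohol at C2, secondary alcohol at C6') | CC(C)C[C@H]1c2c(OC)cc(OC)cc2O[C@]1(CO)CC[C@H]1C(O)[C@@H](C(C)C)CC[C@@H]1C
F6 | step 8 | keto aldehyde (C2 aldehyde, C6' ketone) | CC(C)C[C@H]1c2c(OC)cc(OC)cc2O[C@]1(C=O)CC[C@H]1C(=O)[C@@H](C(C)C)CC[C@@H]1C
F7 | step 8 | C5'=C6' trimethylsilyl enol ether of F6 | CC(C)C[C@H]1c2c(OC)cc(OC)cc2O[C@]1(C=O)CCC1=C(O[Si](C)(C)C)[C@@H](C(C)C)CC[C@@H]1C
F8 | step 8 | dispiro aldol as C2 trimethylsilyl ether (C2–O trans to O1, C6' ketone) | CC(C)C[C@H]1c2c(OC)cc(OC)cc2O[C@]12CC[C@@]3(C(=O)[C@@H](C(C)C)CC[C@@H]3C)[C@@H]2O[Si](C)(C)C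
F9 | step 8 | C6'=C7' enol triflate of F8 (trimethylsilyl ether of 20) | CC(C)C[C@H]1c2c(OC)cc(OC)cc2O[C@]12CC[C@@]3(C(OS(=O)(=O)C(F)(F)F)=C(C(C)C)CC[C@@H]3C)[C@@H]2O[Si](C)(C)C
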